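(Its constants belong to no real substance; the run is a simulation.)

Target is reached through intermediate B, which needs the second reagent, and the starting material attacks that same reagent.

    starting material + partner → intermediate A (k1 = 37.9 L mol⁻¹ h⁻¹)
    second reagent + intermediate A → intermediate B (k2 = 16.7 L mol⁻¹ h⁻¹)
    third reagent + intermediate B → target (k3 = 31.2 L mol⁻¹ h⁻¹)
    starting material + second reagent → side product A (k4 = 158 L mol⁻¹ h⁻¹)
    starting material + intermediate B → side product B (k5 = 9.07 L mol⁻¹ h⁻¹)

common to all: partner 20.0 mM; second reagent 10.0 mM; third reagent 24.0 mM; time 15 h
- amber: starting material 5.0 mM
- violet: starting material 10 mM
- red: starting material 20 mM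
- grey: starting material 40 mM
- ochre: starting material 80 mM

1. [target] at the end for amber, violet, red, grey, ochre, in this order
2. the shape of the row from first to last (falls, then rises / hardly changes / falls all the way / rises, then falls / rises all the way)

- percent here means starting material units held: one side product B counts as two
- "hardly changes" means that all values lie within two and a half points (for a concentration: within two and a half percent of the largest)
- run time (amber): 15 h

I start with how the starting material divides. The split is the rate of its side step over the rate of its step to intermediate A, at the charged [second reagent] and [partner]; it is a selectivity factor with the charges written in: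

split = 158 L mol⁻¹ h⁻¹ × 10.0 mM / (37.9 L mol⁻¹ h⁻¹ × 20.0 mM) = 2.08

For the small extreme I take amber and hold the split fixed. One part of the starting material becomes intermediate A, and the rest takes its own amount of second reagent with it:

[intermediate A] = 5.0 mM / (1 + split) = 1.62 mM

[second reagent] = 6.62 mM

In amber, intermediate B lasts for less time than intermediate A, with half-lives of 0.93 h and 4.2 h. So I pass it straight on and treat the step to intermediate B as pseudo-first-order:

[target] ≈ 1.62 mM × (1 − exp(−16.7 L mol⁻¹ h⁻¹ × 6.62 mM × 15 h)) = 1.31 mM

For the large extreme I take ochre. There the second reagent has a half-life against the starting material of 3.29 min, far shorter than the 4.2 h intermediate A needs. So side product A takes the second reagent before intermediate A can use it.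

Between the extremes stands the break charge, the charge of starting material whose side step, at the fixed split, consumes exactly the charged second reagent:

break charge = 10.0 mM × (1 + 1 / split) = 14.8 mM

Violet's charge of starting material lies under this value and red's lies over it, so I expect [target] to climb with the charge up to violet, then drop from red onward.

The forecast, built on “a fast stage followed by a slow one”, gives 1.3 mM, 1.85 mM, 0.8 mM, 0.09 mM and 0.04 mM, a row that rises, then falls.

The flask gives 1.30 mM, 1.89 mM, 0.737 mM, 0.127 mM and 0.0365 mM: the row rises, then falls.

The row turns at 10 mM, under the break charge of 14.8 mM. Violet, below the break, ends with 20.3% of its second reagent, while red, above it, ends with 0.401% and holds 50.0% of its starting material as intermediate A. Amber proves a part of the reason: with the reaction of starting material and second reagent to side product A taken away, its [target] goes from 1.30 mM to 3.79 mM.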